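**Retrosynthetic overview**

1. Pyranone ring (closed first): the lactone C–O and C3=C4 go back to salicylaldehyde 1 and ylide 2. Forward, the (E)-o-hydroxycinnamate 3 is isomerised by light to the (Z)-ester 4, which lactonises to coumarin 5, as in coumarin biosynthesis.
2. C10 chain (numbered C1' = OCH2 to C8'): C4'–C5' comes from propargylation of prenal 6 with 7 (zinc reagent 8) to alkynol 9. C1'–C2' and the C3' methyl come from syn-carboalumination/hydroxymethylation (alkenylalane 10) to the (E)-diol 11.
3. Aryl ether O–C1': Mitsunobu union of phenol 5 with the primary allylic OH of 11 gives the racemic allylic alcohol 12.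
4. Oxirane ring (closed last, on the complete skeleton): hydroxyl-directed O-atom transfer to the terminal C6'=C7' alkene of 12 with Ti(OiPr)4/L-(+)-DIPT, run as a kinetic resolution, sets C5' and C6' together and gives 13.
5. Ring order: benzene (bought), then pyranone, then oxirane.

Assumption: with the chain numbered as above, the target is the (2'E,5'S,6'S) compound, i.e. the erythro epoxy alcohol; racemic compounds are drawn without a stereo label at C5'.

**Route**

Step 1
Reactants: 1 2,4-dihydroxy-3-methoxybenzaldehyde; 2 ethyl (triphenylphosphoranylidene)acetate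
Product: 5 7-hydroxy-8-methoxy-2H-chromen-2-one, via (E)-cinnamate 3 (not isolated), via (Z)-cinnamate 4 (not isolated)
Conditions: MeCN, 60 °C; then hν (350 nm), 25 °C, 0.02 M, one pot
Reagents that add atoms: none
Why: Wittig olefination with the stabilised ylide gives the (E)-o-hydroxycinnamate 3, and light-driven E→Z isomerisation puts the ester next to the 2-OH so that 4 lactonises spontaneously with loss of ethanol (photoisomerisation–lactonisation, the ring closure plants use for coumarins); no stereocentre is formed.

Step 2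
Reactants: 6 3-methylbut-2-enal (prenal); 7 3-bromoprop-1-yne (propargyl bromide)
Product: 9 rac-6-methylhept-5-en-1-yn-4-ol, via allenylzinc bromide 8 (not isolated)
Conditions: Zn dust, THF/sat. aq NH4Cl, 0 °C → rt
Reagents that add atoms: none
Why: Barbier propargylation, in which the allenylzinc bromide formed in the flask adds 1,2 to the enal through a six-membered SE2' transition state to give the homopropargylic alcohol; the C5' carbinol is formed as a racemate and is resolved in step 5.

Step 3
Reactants: 9 rac-6-methylhept-5-en-1-yn-4-ol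
Product: 11 rac-(2E)-3,7-dimethylocta-2,6-diene-1,5-diol, via alkenylalane 10 (not isolated)
Conditions: Me3Al (3.5 equiv), Cp2ZrCl2 (0.2 equiv), CH2Cl2, 0 °C → rt; then (CH2O)n, THF, 0 °C → rt; aq KNaC4H4O6 (potassium sodium tartrate) work-up
Reagents that add atoms: trimethylaluminium C[Al](C)C; formaldehyde (as paraformaldehyde) C=O
Why: Negishi zirconium-catalysed carboalumination adds Me–Al syn across the terminal alkyne with Al on the terminal carbon, and the (E)-alkenylalane then attacks formaldehyde with retention, so the 2E trisubstituted alkene is fixed by the syn addition while the C6=C7 alkene and the racemic carbinol (as its aluminium alkoxide) are untouched.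

Step 4
Reactants: 5 7-hydroxy-8-methoxy-2H-chromen-2-one; 11 rac-(2E)-3,7-dimethylocta-2,6-diene-1,5-diol
Product: 12 rac-7-{[(2E)-5-hydroxy-3,7-dimethylocta-2,6-dien-1-yl]oxy}-8-methoxy-2H-chromen-2-one
Conditions: PPh3 (1.1 equiv), DIAD (1.1 equiv, slow addition), THF, 0 °C → rt
Reagents that add atoms: none
Why: Mitsunobu etherification, in which the acidic 7-OH (pKa about 8) displaces the oxyphosphonium of the unhindered primary allylic alcohol by SN2 at C1' far faster than the hindered secondary carbinol is activated, and the E geometry prevents the internal OH from closing a ring; no stereocentre is touched.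

Step 5
Reactants: 12 rac-7-{[(2E)-5-hydroxy-3,7-dimethylocta-2,6-dien-1-yl]oxy}-8-methoxy-2H-chromen-2-one
Product: 13 7-{[(2E,5S)-5-[(2S)-3,3-dimethyloxiran-2-yl]-5-hydroxy-3-methylpent-2-en-1-yl]oxy}-8-methoxy-2H-chromen-2-one
Conditions: Ti(OiPr)4 (0.2 equiv), diisopropyl L-(+)-tartrate (0.26 equiv), t-BuOOH (0.55 equiv, in decane), 4 Å MS, CH2Cl2, −20 °C, stopped near 50 % conversion
Reagents that add atoms: tert-butyl hydroperoxide CC(C)(C)OO
Why: Sharpless asymmetric epoxidation run as a kinetic resolution, in which the L-(+)-tartrate catalyst delivers oxygen to the alkene face that makes C6' S and only the (5'S)-carbinol can keep its C4' chain away from the catalyst on that face, so the (S)-half of 12 is epoxidised fast to the erythro (5'S,6'S)-epoxy alcohol while the (R)-half is left behind; the C2'=C3' alkene (only homoallylic to the OH) and the coumarin C3=C4 do not react.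

The unreacted (R)-half of 12 and the minor threo diastereomer are removed by chromatography.

**Compound list**

1 | 2,4-dihydroxy-3-methoxybenzaldehyde | COc1c(O)ccc(C=O)c1O | starting material
2 | ethyl (triphenylphosphoranylidene)acetate | CCOC(=O)C=P(c1ccccc1)(c1ccccc1)c1ccccc1 | starting material
3 | ethyl (2E)-3-(2,4-dihydroxy-3-methoxyphenyl)prop-2-enoate | CCOC(=O)/C=C/c1ccc(O)c(OC)c1O | intermediate
4 | ethyl (2Z)-3-(2,4-dihydroxy-3-methoxyphenyl)prop-2-enoate | CCOC(=O)/C=C\c1ccc(O)c(OC)c1O | intermediate
5 | 7-hydroxy-8-methoxy-2H-chromen-2-one (7-hydroxy-8-methoxycoumarin) | COc1c(O)ccc2ccc(=O)oc12 | intermediate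
6 | 3-methylbut-2-enal | CC(C)=CC=O | starting material
7 | 3-bromoprop-1-yne | C#CCBr | starting material
8 | allenylzinc bromide, CH2=C=CH–ZnBr | C=C=C[Zn]Br | intermediate
9 | rac-6-methylhept-5-en-1-yn-4-ol | C#CCC(O)C=C(C)C | intermediate
10 | (E)-alkenylalane Me2Al–CH=C(CH3)–CH2–CH(OAlMe2)–CH=C(CH3)2 (racemic) | C[Al](C)/C=C(\C)CC(O[Al](C)C)C=C(C)C | intermediate
11 | rac-(2E)-3,7-dimethylocta-2,6-diene-1,5-diol | OC/C=C(\C)CC(O)C=C(C)C | intermediate
12 | rac-7-{[(2E)-5-hydroxy-3,7-dimethylocta-2,6-dien-1-yl]oxy}-8-methoxy-2H-chromen-2-one | COc1c(OC/C=C(\C)CC(O)C=C(C)C)ccc2ccc(=O)oc12 | intermediate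
13 | 7-{[(2E,5S)-5-[(2S)-3,3-dimethyloxiran-2-yl]-5-hydroxy-3-methylpent-2-en-1-yl]oxy}-8-methoxy-2H-chromen-2-one (CNP0166233.1) | COc1c(OC/C=C(\C)C[C@H](O)[C@@H]2OC2(C)C)ccc2ccc(=O)oc12 | target

**Step count**

Total steps: 5. Longest linear sequence: 4 steps (6 → 9 → 11 → 12 → 13); the coumarin branch (1 → 5) is one step.

**Three steps most likely to fail**

Step 5 (highest risk). The cis-methyl on C7' crowds the fast-reacting enantiomer in the titanium tartrate transition state, so the selectivity factor may be modest, and the yield cannot exceed 50 %. The trisubstituted epoxy alcohol can also be opened by the titanium alkoxides, which is why the catalytic loading and sieves are used. The fallback replaces resolution by enantioselective reduction followed by a matched epoxidation, and sets out from 12 (racemate or the recovered (R)-half). Dess–Martin periodinane with NaHCO3 in CH2Cl2 at 0 °C oxidises the carbinol to the ketone 7-{[(2E)-3,7-dimethyl-5-oxoocta-2,6-dien-1-yl]oxy}-8-methoxy-2H-chromen-2-one F1, which is used at once without base to avoid conjugation or loss of the aryloxide. Corey–Bakshi–Shibata reduction with the (R)-methyl oxazaborolidine (0.2 equiv) and catecholborane in toluene at −78 °C then treats the 2-methylpropenyl group as the large substituent and gives the alcohol 7-{[(2E,5S)-5-hydroxy-3,7-dimethylocta-2,6-dien-1-yl]oxy}-8-methoxy-2H-chromen-2-one F2. The same Ti(OiPr)4/L-(+)-DIPT/t-BuOOH epoxidation, now with 1.2 equiv of oxidant and run to full conversion on the matched enantiomer, comes back to the route at 13.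

Step 3. The free homopropargylic OH consumes Me3Al, prolonged reaction can erode the E geometry through chelation, and the alkenylalane may add poorly to paraformaldehyde. The fallback changes the C–C disconnection to a vinylogous aldol and sets out from 6. Commercial methyl 3-methylbut-2-enoate is deprotonated with LiN(i-Pr)2 in THF at −78 °C to the dienolate lithium 1-methoxy-3-methylbuta-1,3-dien-1-olate F3, which is silylated with Me3SiCl to [(1-methoxy-3-methylbuta-1,3-dien-1-yl)oxy]trimethylsilane F4. Vinylogous Mukaiyama aldol of F4 with 6 (BF3·OEt2, CH2Cl2, −78 °C, cold NaHCO3 quench) gives by γ-attack the ester methyl (2E)-5-hydroxy-3,7-dimethylocta-2,6-dienoate F5; any Z isomer lactonises and is separated. Reduction with i-Bu2AlH in CH2Cl2 at −78 °C comes back to the route at 11.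

Step 4. The secondary allylic OH may compete, or SN2' and elimination products may form from the activated allylic alcohol. The fallback masks the secondary alcohol before the chain is completed and sets out from 9. Silylation (t-BuMe2SiCl, imidazole, DMF) gives the ether tert-butyldimethyl[(6-methylhept-5-en-1-yn-4-yl)oxy]silane F6. Carboalumination as in step 3 gives the alkenylalane Me2Al–CH=C(CH3)–CH2–CH(OSiMe2t-Bu)–CH=C(CH3)2 F7, and paraformaldehyde converts it into the alcohol (2E)-5-[(tert-butyldimethylsilyl)oxy]-3,7-dimethylocta-2,6-dien-1-ol F8, which now has a single free OH. Mitsunobu coupling of F8 with 5 (PPh3, DIAD, THF) gives the ether 7-{[(2E)-5-[(tert-butyldimethylsilyl)oxy]-3,7-dimethylocta-2,6-dien-1-yl]oxy}-8-methoxy-2H-chromen-2-one F9, and Bu4NF in THF at 0 °C comes back to the route at 12.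

**Further compounds**

F1 | step 5 | 7-{[(2E)-3,7-dimethyl-5-oxoocta-2,6-dien-1-yl]oxy}-8-methoxy-2H-chromen-2-one | COc1c(OC/C=C(\C)CC(=O)C=C(C)C)ccc2ccc(=O)oc12
F2 | step 5 | 7-{[(2E,5S)-5-hydroxy-3,7-dimethylocta-2,6-dien-1-yl]oxy}-8-methoxy-2H-chromen-2-one | COc1c(OC/C=C(\C)C[C@H](O)C=C(C)C)ccc2ccc(=O)oc12
F3 | step 3 | lithium 1-methoxy-3-methylbuta-1,3-dien-1-olate | COC(O[Li])=CC(C)=C
F4 | step 3 | [(1-methoxy-3-methylbuta-1,3-dien-1-yl)oxy]trimethylsilane | COC(O[Si](C)(C)C)=CC(C)=C
F5 | step 3 | methyl (2E)-5-hydroxy-3,7-dimethylocta-2,6-dienoate (racemic) | COC(=O)/C=C(\C)CC(O)C=C(C)C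
F6 | step 4 | tert-butyldimethyl[(6-methylhept-5-en-1-yn-4-yl)oxy]silane (racemic) | C#CCC(O[Si](C)(C)C(C)(C)C)C=C(C)C
F7 | step 4 | (E)-alkenylalane Me2Al–CH=C(CH3)–CH2–CH(OSiMe2t-Bu)–CH=C(CH3)2 (racemic) | C[Al](C)/C=C(\C)CC(O[Si](C)(C)C(C)(C)C)C=C(C)C
F8 | step 4 | (2E)-5-[(tert-butyldimethylsilyl)oxy]-3,7-dimethylocta-2,6-dien-1-ol (racemic) | OC/C=C(\C)CC(O[Si](C)(C)C(C)(C)C)C=C(C)C
F9 | step 4 | 7-{[(2E)-5-[(tert-butyldimethylsilyl)oxy]-3,7-dimethylocta-2,6-dien-1-yl]oxy}-8-methoxy-2H-chromen-2-one (racemic) | COc1c(OC/C=C(\C)CC(O[Si](C)(C)C(C)(C)C)C=C(C)C)ccc2ccc(=O)oc12
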